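**Plan**

1. Cuts: (a) the bond from the enone β-carbon of ring A (cyclohexenone) to the CH2CH2 linker, (b) in ring A the bond between the carbonyl carbon and the methyl-bearing α-carbon, (c) in the left half one C–C bond of ring C (cyclohexane) and the O–CMe2 bond of ring D (oxepane).
2. Enabling feature: the C(=O)–C(Me)=C(linker) unit of ring A is a 1,3-transposed aldol retron. With the oxygen moved to the linker carbon, the C(=O)–C(Me) bond is the C=C of a 2-methylcyclohexenone, and ring B (the cyclohexane carrying the tertiary alcohol and the CMe2 group) holds a propanoyl and a CH2CHO arm cis on adjacent carbons (a 1,5-keto aldehyde).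
3. Right half: ring B is elaborated from 4,4-dimethylcyclohexenone (steps 1–7); ring A is closed by intramolecular aldol condensation (step 8).
4. Left half: an acyclic geranyl-derived bis-epoxide allylsilane closes rings D and C in one epoxide-opening cascade (step 13) and is taken on to a terminal alkyne (steps 14–19).
5. Union: alkynylcerium addition to the ring A ketone, oxidative 1,3-transposition with pyridinium chlorochromate (sets the target C=O and the tetrasubstituted C=C), alkyne hydrogenation, desilylation (steps 20–23).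
6. Stereochemistry: right half, one centre by copper-catalysed asymmetric conjugate addition, the other two relayed from it (anti epoxidation, trans-diaxial opening). Left half, two C–O centres by Shi epoxidation, two centres by the chair cascade, the tertiary carbinol by substrate-controlled epoxidation and hydride opening.

Key step: step 8

Remark: the L-sorbose-derived enantiomer of the Shi ketone, the phosphoramidite ligand and the Ohira–Bestmann reagent are taken as purchasable. Names number the right half as a cyclohexane or naphthalenone and the left half as a 1-benzoxepine.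

**Right half**

Step 1
Reactants: 1 4,4-dimethylcyclohex-2-en-1-one; 2 2-bromobut-1-ene
Product: 5 {[(3R)-3-(but-1-en-2-yl)-4,4-dimethylcyclohex-1-en-1-yl]oxy}trimethylsilane, via alkenylalane 3 (not isolated), via aluminium enolate 4 (not isolated)
Conditions: 2, t-BuLi (2 equiv), Et2O, −78 °C; Me2AlCl, −78 to −30 °C; then 1, Cu(O2CC4H3S) (copper thiophene-2-carboxylate, 5 mol%), O,O′-(S)-binaphthyl N,N-bis[(S)-1-phenylethyl]phosphoramidite (10 mol%; the ligand antipode that delivers 3R is used), Et2O, −30 °C; then Me3SiOTf, THF, −30 to 0 °C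
Reagents that add atoms: trimethylsilyl trifluoromethanesulfonate, C[Si](C)(C)OS(=O)(=O)C(F)(F)F
Why: Copper-catalysed asymmetric conjugate addition of an alkenylalane (the sp2 group transfers in preference to methyl) should set C3 as R under control of the chiral phosphoramidite–copper complex, and O-silylation of the aluminium enolate fixes the enolate regiochemistry toward C2.

Step 2
Reactants: 5 {[(3R)-3-(but-1-en-2-yl)-4,4-dimethylcyclohex-1-en-1-yl]oxy}trimethylsilane
Product: 7 (3R)-3-(but-1-en-2-yl)-4,4-dimethylcyclohex-1-en-1-yl trifluoromethanesulfonate, via lithium enolate 6 (not isolated)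
Conditions: MeLi, THF, 0 °C; then N-(5-chloropyridin-2-yl)-N-(trifluoromethylsulfonyl)trifluoromethanesulfonamide (Comins' reagent), −78 to 0 °C; aq. NH4Cl
Reagents that add atoms: Comins' reagent, O=S(=O)(N(c1ccc(Cl)cn1)S(=O)(=O)C(F)(F)F)C(F)(F)F
Why: Methyllithium cleaves the silyl enol ether to the regiodefined lithium enolate, which is O-triflated (enol triflate synthesis) before it can equilibrate; C3 is not touched.

Step 3
Reactants: 7 (3R)-3-(but-1-en-2-yl)-4,4-dimethylcyclohex-1-en-1-yl trifluoromethanesulfonate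
Product: 8 (3R)-3-(but-1-en-2-yl)-1,4,4-trimethylcyclohex-1-ene
Conditions: MeMgBr, Fe(acac)3 (5 mol%), THF/NMP, −30 to 0 °C
Reagents that add atoms: methylmagnesium bromide, C[Mg]Br
Why: Iron-catalysed Kumada-type cross-coupling of an alkenyl triflate with a methyl Grignard reagent (Fürstner conditions) installs the ring methyl group and leaves the 1,1-disubstituted alkene alone.

Step 4
Reactants: 8 (3R)-3-(but-1-en-2-yl)-1,4,4-trimethylcyclohex-1-ene
Product: 9 (1R,2R,6S)-2-(but-1-en-2-yl)-3,3,6-trimethyl-7-oxabicyclo[4.1.0]heptane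
Conditions: mCPBA (1.0 equiv), NaHCO3, CH2Cl2, −20 to 0 °C
Reagents that add atoms: 3-chloroperoxybenzoic acid, OOC(=O)c1cccc(Cl)c1
Why: Prilezhaev epoxidation is chemoselective for the trisubstituted ring alkene over the hindered 1,1-disubstituted side-chain alkene and should occur anti to the allylic butenyl group, which shields its own face in either half-chair; this sets both epoxide carbons.

Step 5
Reactants: 9 (1R,2R,6S)-2-(but-1-en-2-yl)-3,3,6-trimethyl-7-oxabicyclo[4.1.0]heptane
Product: 10 (1S,2S,3R)-3-(but-1-en-2-yl)-1,4,4-trimethyl-2-(prop-2-en-1-yl)cyclohexan-1-ol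
Conditions: allylMgCl, CuI (10 mol%), THF, −20 to 25 °C; aq. NH4Cl
Reagents that add atoms: allylmagnesium chloride, C=CC[Mg]Cl
Why: Copper-catalysed Grignard opening of the epoxide at its secondary carbon in the trans-diaxial (Fürst–Plattner) sense inverts that carbon, so the allyl group ends cis to the butenyl group and trans to the tertiary hydroxyl, whose configuration is kept from the epoxide.

Step 6
Reactants: 10 (1S,2S,3R)-3-(but-1-en-2-yl)-1,4,4-trimethyl-2-(prop-2-en-1-yl)cyclohexan-1-ol
Product: 11 triethyl{[(1S,2S,3R)-3-(but-1-en-2-yl)-1,4,4-trimethyl-2-(prop-2-en-1-yl)cyclohexyl]oxy}silane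
Conditions: Et3SiOTf, 2,6-lutidine, CH2Cl2, −78 to 0 °C
Reagents that add atoms: triethylsilyl trifluoromethanesulfonate, CC[Si](CC)(CC)OS(=O)(=O)C(F)(F)F
Why: Silyl triflate protection of the tertiary alcohol prevents lactol formation with the aldehyde of step 7 and alkoxide formation in step 20; no stereocentre is affected.

Step 7
Reactants: 11 triethyl{[(1S,2S,3R)-3-(but-1-en-2-yl)-1,4,4-trimethyl-2-(prop-2-en-1-yl)cyclohexyl]oxy}silane
Product: 13 2-[(1S,2S,6R)-2,5,5-trimethyl-6-propanoyl-2-[(triethylsilyl)oxy]cyclohexyl]acetaldehyde, via bis-ozonide 12 (not isolated)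
Conditions: O3, CH2Cl2, −78 °C; then PPh3, −78 to 25 °C
Reagents that add atoms: ozone, [O-][O+]=O
Why: Ozonolysis with reductive work-up cleaves both terminal alkenes in one operation, the 1,1-disubstituted one to the ethyl ketone and the allyl group to the CH2CHO arm; no base is present, so the cis relationship is kept.

Step 8
Reactants: 13 2-[(1S,2S,6R)-2,5,5-trimethyl-6-propanoyl-2-[(triethylsilyl)oxy]cyclohexyl]acetaldehyde
Product: 15 (4aS,5S,8aR)-2,5,8,8-tetramethyl-5-[(triethylsilyl)oxy]-4a,5,6,7,8,8a-hexahydronaphthalen-1(4H)-one, via aldol adduct 14 (not isolated)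
Conditions: piperidine (0.5 equiv), AcOH (0.5 equiv), toluene (0.01 M), 4 Å molecular sieves, 60 °C
Reagents that add atoms: none
Why: The enol of the ethyl ketone attacks, through its CH2 carbon, the aldehyde (activated as its iminium ion) and so forms the bond that, after the transposition of step 21, is the C(=O)–C(Me) bond of ring A; E1cB loss of water then gives the conjugated 2-methylenone. The closest known reaction type is the intramolecular aldol condensation of a 1,5-keto aldehyde, the ring-closing half of a Robinson annulation. Ring A closes in the 6-(enolendo)-exo-trig mode. No new stereocentre is retained, because the carbinol and α-carbons both become sp2, and the cis ring fusion is the cis-1,2 relationship already present in 13. The step needs enolisation toward the ethyl CH2 and pairing of ketone donor with aldehyde acceptor; every other donor–acceptor pairing would close a four-membered ring. It also needs the ring methine α to the ketone to keep its configuration; that C–H is flanked by the quaternary CMe2 carbon and should enolise slowly in the buffered, weakly basic medium.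

**Left half**

Step 9
Reactants: 16 methyl acetoacetate; 17 geranyl bromide
Product: 19 methyl (6E)-7,11-dimethyl-3-oxododeca-6,10-dienoate, via acetoacetate dianion 18 (not isolated)
Conditions: NaH, THF, 0 °C; n-BuLi, 0 °C; then 17, 0 to 25 °C; aq. NH4Cl
Reagents that add atoms: none
Why: Weiler dianion alkylation: the γ-carbon of the acetoacetate dianion is the more nucleophilic site and displaces the allylic bromide by SN2 with the E alkene unchanged.

Step 10
Reactants: 19 methyl (6E)-7,11-dimethyl-3-oxododeca-6,10-dienoate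
Product: 20 methyl (2Z,6E)-3-[(diethoxyphosphoryl)oxy]-7,11-dimethyldodeca-2,6,10-trienoate
Conditions: NaH, Et2O, 0 °C; then ClP(O)(OEt)2
Reagents that add atoms: diethyl chlorophosphate, CCOP(=O)(Cl)OCC
Why: O-phosphorylation of the chelated sodium enolate in ether gives the (Z)-enol phosphate (Weiler), the geometry that later places the ester equatorial.

Step 11
Reactants: 20 methyl (2Z,6E)-3-[(diethoxyphosphoryl)oxy]-7,11-dimethyldodeca-2,6,10-trienoate
Product: 21 methyl (2Z,6E)-7,11-dimethyl-3-[(trimethylsilyl)methyl]dodeca-2,6,10-trienoate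
Conditions: Me3SiCH2MgCl, Ni(acac)2 (5 mol%), THF, 0 to 25 °C
Reagents that add atoms: (trimethylsilyl)methylmagnesium chloride, C[Si](C)(C)C[Mg]Cl
Why: Nickel-catalysed Kumada-type coupling of the enol phosphate proceeds with retention of alkene geometry and gives the (Z)-allylsilane that will terminate the cascade.

Step 12
Reactants: 21 methyl (2Z,6E)-7,11-dimethyl-3-[(trimethylsilyl)methyl]dodeca-2,6,10-trienoate
Product: 22 methyl (2Z)-5-[(2S,3S)-3-{2-[(2S)-3,3-dimethyloxiran-2-yl]ethyl}-3-methyloxiran-2-yl]-3-[(trimethylsilyl)methyl]pent-2-enoate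
Conditions: L-sorbose-derived enantiomer of the Shi ketone (0.6 equiv), KHSO5 (as the triple salt 2KHSO5·KHSO4·K2SO4), K2CO3, Bu4NHSO4, MeCN/CH2(OMe)2/aq. Na2B4O7 buffer (pH 10.5), 0 °C
Reagents that add atoms: potassium peroxymonosulfate, [K+].[O-]S(=O)(=O)OO
Why: Shi asymmetric epoxidation (chiral dioxirane, spiro transition state) attacks the two electron-rich trisubstituted alkenes and not the electron-poor enoate; this ketone enantiomer should give the (S,S) and (S) epoxides, which fix three C–O stereocentres.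

Step 13
Reactants: 22 methyl (2Z)-5-[(2S,3S)-3-{2-[(2S)-3,3-dimethyloxiran-2-yl]ethyl}-3-methyloxiran-2-yl]-3-[(trimethylsilyl)methyl]pent-2-enoate
Product: 24 methyl (3S,5aS,6R,9aS)-3-hydroxy-2,2,5a-trimethyl-7-methylidenedecahydro-1-benzoxepine-6-carboxylate, via silyl ether 23 (not isolated)
Conditions: Me3SiOTf (0.3 equiv), 2,6-di-tert-butyl-4-methylpyridine, CH2Cl2, −78 °C; then aq. HCl (0.5 M), THF, 0 °C
Reagents that add atoms: none
Why: Lewis-acid-triggered epoxide-opening cascade (tandem oxa- and carbacyclisation with an allylsilane terminator): the internal epoxide oxygen opens the silylated terminal epoxide at its tertiary carbon to a bicyclic epoxonium ion, the (Z)-allylsilane opens that ion at its tertiary carbon with inversion through a chair transition state (ring C forms and the oxacycle grows to the seven-membered ring D, trans-fused, with axial methyl and equatorial ester), loss of Me3Si+ leaves the exocyclic alkene, and the two C–O centres come unchanged from 22.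

Step 14
Reactants: 24 methyl (3S,5aS,6R,9aS)-3-hydroxy-2,2,5a-trimethyl-7-methylidenedecahydro-1-benzoxepine-6-carboxylate
Product: 25 methyl (3S,5aS,6R,9aS)-3-[(tert-butyldimethylsilyl)oxy]-2,2,5a-trimethyl-7-methylidenedecahydro-1-benzoxepine-6-carboxylate
Conditions: t-BuMe2SiOTf, 2,6-lutidine, CH2Cl2, 0 °C
Reagents that add atoms: tert-butyldimethylsilyl trifluoromethanesulfonate, CC(C)(C)[Si](C)(C)OS(=O)(=O)C(F)(F)F
Why: Silyl triflate protection of the hindered secondary alcohol, which would otherwise be oxidised in steps 18 and 21.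

Step 15
Reactants: 25 methyl (3S,5aS,6R,9aS)-3-[(tert-butyldimethylsilyl)oxy]-2,2,5a-trimethyl-7-methylidenedecahydro-1-benzoxepine-6-carboxylate
Product: 26 methyl (3S,5aS,6S,7S,9aS)-3-[(tert-butyldimethylsilyl)oxy]-2,2,5a-trimethyloctahydro-2H-spiro[1-benzoxepine-7,2'-oxirane]-6-carboxylate (oxirane oxygen equatorial)
Conditions: mCPBA, NaHCO3, CH2Cl2, 0 °C
Reagents that add atoms: 3-chloroperoxybenzoic acid, OOC(=O)c1cccc(Cl)c1
Why: Prilezhaev epoxidation of the exocyclic alkene from the equatorial direction, the axial approach being blocked by the 1,3-diaxial angular methyl group, places the oxirane oxygen where the tertiary hydroxyl must be.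

Step 16
Reactants: 26 methyl (3S,5aS,6S,7S,9aS)-3-[(tert-butyldimethylsilyl)oxy]-2,2,5a-trimethyloctahydro-2H-spiro[1-benzoxepine-7,2'-oxirane]-6-carboxylate
Product: 27 (3S,5aS,6R,7S,9aS)-3-[(tert-butyldimethylsilyl)oxy]-6-(hydroxymethyl)-2,2,5a,7-tetramethyldecahydro-1-benzoxepin-7-ol
Conditions: LiAlH4, THF, 0 to 40 °C; aq. NaOH work-up
Reagents that add atoms: none
Why: Hydride reduction takes the ester to the primary alcohol and opens the spiro-epoxide at its CH2 terminus (SN2), which creates the axial methyl group and leaves the tertiary C–O configuration untouched.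

Step 17
Reactants: 27 (3S,5aS,6R,7S,9aS)-3-[(tert-butyldimethylsilyl)oxy]-6-(hydroxymethyl)-2,2,5a,7-tetramethyldecahydro-1-benzoxepin-7-ol
Product: 28 tert-butyldimethyl{[(3S,5aS,6R,7S,9aS)-2,2,5a,7-tetramethyl-7-[(triethylsilyl)oxy]-6-{[(triethylsilyl)oxy]methyl}decahydro-1-benzoxepin-3-yl]oxy}silane
Conditions: Et3SiOTf (2.5 equiv), 2,6-lutidine, CH2Cl2, −78 to 0 °C
Reagents that add atoms: triethylsilyl trifluoromethanesulfonate, CC[Si](CC)(CC)OS(=O)(=O)C(F)(F)F
Why: Exhaustive silylation protects the tertiary alcohol (a free β-hydroxy aldehyde would be open to retro-aldol cleavage) and turns the primary alcohol into the substrate of step 18.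

Step 18
Reactants: 28 tert-butyldimethyl{[(3S,5aS,6R,7S,9aS)-2,2,5a,7-tetramethyl-7-[(triethylsilyl)oxy]-6-{[(triethylsilyl)oxy]methyl}decahydro-1-benzoxepin-3-yl]oxy}silane
Product: 29 (3S,5aS,6S,7S,9aS)-3-[(tert-butyldimethylsilyl)oxy]-2,2,5a,7-tetramethyl-7-[(triethylsilyl)oxy]decahydro-1-benzoxepine-6-carbaldehyde
Conditions: (COCl)2, DMSO, CH2Cl2, −78 to −30 °C; then Et3N, −78 to 25 °C
Reagents that add atoms: none
Why: Swern oxidation applied to a primary triethylsilyl ether, which the chlorosulfonium reagent cleaves and oxidises to the aldehyde in one pot while the tertiary triethylsilyl and secondary tert-butyldimethylsilyl ethers stay; the formyl group is equatorial, so the α-centre is not at risk.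

Step 19
Reactants: 29 (3S,5aS,6S,7S,9aS)-3-[(tert-butyldimethylsilyl)oxy]-2,2,5a,7-tetramethyl-7-[(triethylsilyl)oxy]decahydro-1-benzoxepine-6-carbaldehyde
Product: 30 tert-butyl{[(3S,5aS,6S,7S,9aS)-6-ethynyl-2,2,5a,7-tetramethyl-7-[(triethylsilyl)oxy]decahydro-1-benzoxepin-3-yl]oxy}dimethylsilane
Conditions: dimethyl (1-diazo-2-oxopropyl)phosphonate, K2CO3, MeOH, 0 to 25 °C
Reagents that add atoms: dimethyl (1-diazo-2-oxopropyl)phosphonate, CC(=O)C(=[N+]=[N-])P(=O)(OC)OC
Why: Seyferth–Gilbert homologation with the Ohira–Bestmann reagent converts the aldehyde into the terminal alkyne with one added carbon under mild base; the equatorial configuration of the α-carbon is the thermodynamic one.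

**Union and end game**

Step 20
Reactants: 30 tert-butyl{[(3S,5aS,6S,7S,9aS)-6-ethynyl-2,2,5a,7-tetramethyl-7-[(triethylsilyl)oxy]decahydro-1-benzoxepin-3-yl]oxy}dimethylsilane; 15 (4aS,5S,8aR)-2,5,8,8-tetramethyl-5-[(triethylsilyl)oxy]-4a,5,6,7,8,8a-hexahydronaphthalen-1(4H)-one
Product: 33 tertiary propargylic alcohol from 1,2-addition of the alkyne carbon of 30 to the carbonyl of 15 (both epimers at the new carbinol carbon), via lithium acetylide 31 (not isolated), via cerium acetylide 32 (not isolated)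
Conditions: 30, n-BuLi, THF, −78 °C; anhydrous CeCl3, THF, −78 °C; then 15, −78 to −40 °C; aq. NH4Cl
Reagents that add atoms: none
Why: 1,2-Addition of an alkynylcerium reagent (Imamoto conditions): the small, weakly basic nucleophile should add to the hindered, enolisable ketone without deprotonating the ring-fusion methine, and the mixture at the new carbinol centre does not matter because step 21 destroys it.

Step 21
Reactants: 33 tertiary propargylic alcohol (both epimers)
Product: 34 enynone: tris(silyl ether) of the target with C≡C in place of the CH2CH2 linker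
Conditions: [C5H5NH][CrO3Cl] (pyridinium chlorochromate), NaOAc, 4 Å molecular sieves, CH2Cl2, 25 °C
Reagents that add atoms: pyridinium chlorochromate, [O-][Cr](=O)(=O)Cl.c1cc[nH+]cc1
Why: Dauben–Babler oxidative 1,3-transposition: the chromate ester of the tertiary allylic alcohol shifts by a [3,3]-sigmatropic path to the secondary allylic carbon and is oxidised, which puts the carbonyl on the former aldol carbon and the tetrasubstituted alkene between the methyl-bearing and alkynyl-bearing carbons; both carbinol epimers converge.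

Step 22
Reactants: 34 enynone
Product: 35 tris(silyl ether) of the target (secondary tert-butyldimethylsilyl ether; two tertiary triethylsilyl ethers)
Conditions: H2 (1 atm), Pd/C (5 wt%), EtOAc, 25 °C, stopped after 2 equiv of H2
Reagents that add atoms: none
Why: Heterogeneous catalytic hydrogenation should saturate the alkyne (through the dienone) much faster than the tetrasubstituted, sterically shielded enone C=C, giving the CH2CH2 linker without touching a stereocentre.

Step 23
Reactants: 35 tris(silyl ether) of the target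
Product: 36 target
Conditions: HF·pyridine, pyridine, THF, 0 to 40 °C
Reagents that add atoms: none
Why: Fluoride-mediated global desilylation, buffered with pyridine, removes the two tertiary triethylsilyl ethers and the secondary tert-butyldimethylsilyl ether without dehydrating the tertiary alcohols or epimerising the γ-position of the enone.

**Compound list**

1 | 4,4-dimethylcyclohex-2-en-1-one | CC1(C)CCC(=O)C=C1 | starting material
2 | 2-bromobut-1-ene | C=C(Br)CC | starting material
3 | (but-1-en-2-yl)dimethylaluminium | C=C(CC)[Al](C)C | intermediate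
4 | dimethylaluminium enolate of (3R)-3-(but-1-en-2-yl)-4,4-dimethylcyclohexanone | C=C(CC)[C@@H]1C=C(O[Al](C)C)CCC1(C)C | intermediate
5 | {[(3R)-3-(but-1-en-2-yl)-4,4-dimethylcyclohex-1-en-1-yl]oxy}trimethylsilane | C=C(CC)[C@@H]1C=C(O[Si](C)(C)C)CCC1(C)C | intermediate
6 | lithium (3R)-3-(but-1-en-2-yl)-4,4-dimethylcyclohex-1-en-1-olate | C=C(CC)[C@@H]1C=C([O-])CCC1(C)C.[Li+] | intermediate
7 | (3R)-3-(but-1-en-2-yl)-4,4-dimethylcyclohex-1-en-1-yl trifluoromethanesulfonate | C=C(CC)[C@@H]1C=C(OS(=O)(=O)C(F)(F)F)CCC1(C)C | intermediate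
8 | (3R)-3-(but-1-en-2-yl)-1,4,4-trimethylcyclohex-1-ene | C=C(CC)[C@@H]1C=C(C)CCC1(C)C | intermediate
9 | (1R,2R,6S)-2-(but-1-en-2-yl)-3,3,6-trimethyl-7-oxabicyclo[4.1.0]heptane | C=C(CC)[C@@H]1[C@H]2O[C@@]2(C)CCC1(C)C | intermediate
10 | (1S,2S,3R)-3-(but-1-en-2-yl)-1,4,4-trimethyl-2-(prop-2-en-1-yl)cyclohexan-1-ol | C=C(CC)[C@@H]1[C@H](CC=C)[C@@](C)(O)CCC1(C)C | intermediate
11 | triethyl{[(1S,2S,3R)-3-(but-1-en-2-yl)-1,4,4-trimethyl-2-(prop-2-en-1-yl)cyclohexyl]oxy}silane | C=C(CC)[C@@H]1[C@H](CC=C)[C@@](C)(O[Si](CC)(CC)CC)CCC1(C)C | intermediate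
12 | bis(1,2,4-trioxolane) from 11 (both alkenes as secondary ozonides) | CCC1(OCOO1)[C@@H]2[C@H](CC3OCOO3)[C@@](C)(O[Si](CC)(CC)CC)CCC2(C)C | intermediate
13 | 2-[(1S,2S,6R)-2,5,5-trimethyl-6-propanoyl-2-[(triethylsilyl)oxy]cyclohexyl]acetaldehyde | CCC(=O)[C@@H]1[C@H](CC=O)[C@@](C)(O[Si](CC)(CC)CC)CCC1(C)C | intermediate
14 | (4aS,5S,8aR)-3-hydroxy-2,5,8,8-tetramethyl-5-[(triethylsilyl)oxy]octahydronaphthalen-1(2H)-one (epimers at C2 and C3) | O=C1C(C)C(O)C[C@H]2[C@@H]1C(C)(C)CC[C@]2(C)O[Si](CC)(CC)CC | intermediate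
15 | (4aS,5S,8aR)-2,5,8,8-tetramethyl-5-[(triethylsilyl)oxy]-4a,5,6,7,8,8a-hexahydronaphthalen-1(4H)-one (cis-fused) | O=C1C(C)=CC[C@H]2[C@@H]1C(C)(C)CC[C@]2(C)O[Si](CC)(CC)CC | intermediate
16 | methyl acetoacetate | COC(=O)CC(C)=O | starting material
17 | geranyl bromide, (2E)-1-bromo-3,7-dimethylocta-2,6-diene | BrC/C=C(\C)CCC=C(C)C | starting material
18 | sodium lithium dianion of methyl acetoacetate | [Na+].[Li+].COC(=O)[CH-]C(=O)[CH2-] | intermediate
19 | methyl (6E)-7,11-dimethyl-3-oxododeca-6,10-dienoate | COC(=O)CC(=O)CC/C=C(\C)CCC=C(C)C | intermediate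
20 | methyl (2Z,6E)-3-[(diethoxyphosphoryl)oxy]-7,11-dimethyldodeca-2,6,10-trienoate | COC(=O)/C=C(\OP(=O)(OCC)OCC)CC/C=C(\C)CCC=C(C)C | intermediate
21 | methyl (2Z,6E)-7,11-dimethyl-3-[(trimethylsilyl)methyl]dodeca-2,6,10-trienoate | COC(=O)/C=C(\C[Si](C)(C)C)CC/C=C(\C)CCC=C(C)C | intermediate
22 | methyl (2Z)-5-[(2S,3S)-3-{2-[(2S)-3,3-dimethyloxiran-2-yl]ethyl}-3-methyloxiran-2-yl]-3-[(trimethylsilyl)methyl]pent-2-enoate | COC(=O)/C=C(\C[Si](C)(C)C)CC[C@@H]1O[C@@]1(C)CC[C@@H]1OC1(C)C | intermediate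
23 | methyl (3S,5aS,6R,9aS)-2,2,5a-trimethyl-7-methylidene-3-[(trimethylsilyl)oxy]decahydro-1-benzoxepine-6-carboxylate | COC(=O)[C@H]1[C@]2(C)CC[C@H](O[Si](C)(C)C)C(C)(C)O[C@H]2CCC1=C | intermediate
24 | methyl (3S,5aS,6R,9aS)-3-hydroxy-2,2,5a-trimethyl-7-methylidenedecahydro-1-benzoxepine-6-carboxylate (trans-fused) | COC(=O)[C@H]1[C@]2(C)CC[C@H](O)C(C)(C)O[C@H]2CCC1=C | intermediate
25 | methyl (3S,5aS,6R,9aS)-3-[(tert-butyldimethylsilyl)oxy]-2,2,5a-trimethyl-7-methylidenedecahydro-1-benzoxepine-6-carboxylate | COC(=O)[C@H]1[C@]2(C)CC[C@H](O[Si](C)(C)C(C)(C)C)C(C)(C)O[C@H]2CCC1=C | intermediate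
26 | methyl (3S,5aS,6S,7S,9aS)-3-[(tert-butyldimethylsilyl)oxy]-2,2,5a-trimethyloctahydro-2H-spiro[1-benzoxepine-7,2'-oxirane]-6-carboxylate | COC(=O)[C@H]1[C@]2(C)CC[C@H](O[Si](C)(C)C(C)(C)C)C(C)(C)O[C@H]2CC[C@@]13CO3 | intermediate
27 | (3S,5aS,6R,7S,9aS)-3-[(tert-butyldimethylsilyl)oxy]-6-(hydroxymethyl)-2,2,5a,7-tetramethyldecahydro-1-benzoxepin-7-ol | OC[C@H]1[C@]2(C)CC[C@H](O[Si](C)(C)C(C)(C)C)C(C)(C)O[C@H]2CC[C@]1(C)O | intermediate
28 | tert-butyldimethyl{[(3S,5aS,6R,7S,9aS)-2,2,5a,7-tetramethyl-7-[(triethylsilyl)oxy]-6-{[(triethylsilyl)oxy]methyl}decahydro-1-benzoxepin-3-yl]oxy}silane | CC[Si](CC)(CC)OC[C@H]1[C@]2(C)CC[C@H](O[Si](C)(C)C(C)(C)C)C(C)(C)O[C@H]2CC[C@]1(C)O[Si](CC)(CC)CC | intermediate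
29 | (3S,5aS,6S,7S,9aS)-3-[(tert-butyldimethylsilyl)oxy]-2,2,5a,7-tetramethyl-7-[(triethylsilyl)oxy]decahydro-1-benzoxepine-6-carbaldehyde | O=C[C@H]1[C@]2(C)CC[C@H](O[Si](C)(C)C(C)(C)C)C(C)(C)O[C@H]2CC[C@]1(C)O[Si](CC)(CC)CC | intermediate
30 | tert-butyl{[(3S,5aS,6S,7S,9aS)-6-ethynyl-2,2,5a,7-tetramethyl-7-[(triethylsilyl)oxy]decahydro-1-benzoxepin-3-yl]oxy}dimethylsilane | C#C[C@H]1[C@]2(C)CC[C@H](O[Si](C)(C)C(C)(C)C)C(C)(C)O[C@H]2CC[C@]1(C)O[Si](CC)(CC)CC | intermediate
31 | lithium acetylide of 30 | [Li]C#C[C@H]1[C@]2(C)CC[C@H](O[Si](C)(C)C(C)(C)C)C(C)(C)O[C@H]2CC[C@]1(C)O[Si](CC)(CC)CC | intermediate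
32 | dichlorocerium acetylide of 30 | Cl[Ce](Cl)C#C[C@H]1[C@]2(C)CC[C@H](O[Si](C)(C)C(C)(C)C)C(C)(C)O[C@H]2CC[C@]1(C)O[Si](CC)(CC)CC | intermediate
33 | tertiary propargylic alcohol: 15 with its C=O carbon converted into C(OH) bearing the ethynyl carbon of 30 (epimers at that carbon) | OC1(C#C[C@H]3[C@]4(C)CC[C@H](O[Si](C)(C)C(C)(C)C)C(C)(C)O[C@H]4CC[C@]3(C)O[Si](CC)(CC)CC)C(C)=CC[C@H]2[C@@H]1C(C)(C)CC[C@]2(C)O[Si](CC)(CC)CC | intermediate
34 | enynone: (4aR,8S,8aS)-3,5,5,8-tetramethyl-8-[(triethylsilyl)oxy]-4a,5,6,7,8,8a-hexahydronaphthalen-2(1H)-one carrying at C4 the ethynyl group of 30 | CC1=C(C#C[C@H]3[C@]4(C)CC[C@H](O[Si](C)(C)C(C)(C)C)C(C)(C)O[C@H]4CC[C@]3(C)O[Si](CC)(CC)CC)[C@@H]2[C@H](CC1=O)[C@@](C)(O[Si](CC)(CC)CC)CCC2(C)C | intermediate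
35 | tris(silyl ether) of the target: 34 with CH2CH2 in place of C≡C | CC1=C(CC[C@H]3[C@]4(C)CC[C@H](O[Si](C)(C)C(C)(C)C)C(C)(C)O[C@H]4CC[C@]3(C)O[Si](CC)(CC)CC)[C@@H]2[C@H](CC1=O)[C@@](C)(O[Si](CC)(CC)CC)CCC2(C)C | intermediate
36 | target | CC1=C(CC[C@H]2[C@]3(C)CC[C@H](O)C(C)(C)O[C@H]3CC[C@]2(C)O)[C@@H]2[C@H](CC1=O)[C@@](C)(O)CCC2(C)C | target

**Summary**

Total step count: 23. Longest linear sequence: 15 steps (steps 9–19, then 20–23).

**Steps most likely to fail**

Step 5. The axial SN2 attack at the secondary epoxide carbon is hindered by the adjacent butenyl group and a 1,3-diaxial methyl group, so attack at the tertiary carbon or magnesium-induced rearrangement of the epoxide may compete. The fallback sets out from 9 and uses the smallest carbon nucleophile without a Lewis acid: LiC≡CH·ethylenediamine in DMSO should open the epoxide trans-diaxially at the secondary carbon to give (1S,2R,3R)-3-(but-1-en-2-yl)-2-ethynyl-1,4,4-trimethylcyclohexan-1-ol F1. Et3SiOTf with 2,6-lutidine gives its triethylsilyl ether F2. Anti-Markovnikov hydration of the terminal alkyne (dicyclohexylborane, then NaBO3 in water) gives 2-[(1S,2S,6R)-6-(but-1-en-2-yl)-2,5,5-trimethyl-2-[(triethylsilyl)oxy]cyclohexyl]acetaldehyde F3. Ozonolysis of the one remaining alkene (O3, then PPh3) comes back to the route at 13.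

Step 8. The ring-fusion methine α to the ketone may epimerise (cis to trans) under the condensation conditions, or intermolecular aldehyde condensation may outrun cyclisation. The fallback sets out from 13 and closes the same bond as a Lewis-acid-mediated Mukaiyama aldol reaction of a preformed, regiodefined enol ether. Aldehyde-selective acetalisation (MeOSiMe3, Me3SiOTf cat., CH2Cl2, −78 °C) gives 1-[(1R,2S,3S)-2-(2,2-dimethoxyethyl)-3,6,6-trimethyl-3-[(triethylsilyl)oxy]cyclohexyl]propan-1-one F4. Kinetic deprotonation at the ethyl CH2 (LiN(iPr)2, THF, −78 °C, then Me3SiCl) gives the trimethylsilyl enol ether F5. Me3SiOTf (cat., CH2Cl2, −78 °C) closes ring A onto the oxocarbenium ion to give the β-methoxy ketone (4aS,5S,8aR)-3-methoxy-2,5,8,8-tetramethyl-5-[(triethylsilyl)oxy]octahydronaphthalen-1(2H)-one F6. Elimination of methanol with DBU comes back to the route at 15.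

Step 22. The hydrogenation may over-reduce the tetrasubstituted enone C=C or stall at the dienone on the hindered alkyne. The fallback sets out from 29 and joins the halves through an sp3 nucleophile, so no hydrogenation is needed. Wittig methylenation (Ph3P=CH2) gives the 6-ethenyl analogue of 30, vinyl compound F7. Hydroboration–oxidation (9-BBN, then NaOH/H2O2) gives the 6-(2-hydroxyethyl) analogue, primary alcohol F8. I2, PPh3 and imidazole give the 6-(2-iodoethyl) analogue, iodide F9. Iodine–lithium exchange (t-BuLi, −78 °C), transmetallation to CeCl3 and addition to 15 give the tertiary allylic alcohol with the saturated linker F10. Oxidative 1,3-transposition with pyridinium chlorochromate comes back to the route at 35.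

**Further compounds**

F1 | step 5 | (1S,2R,3R)-3-(but-1-en-2-yl)-2-ethynyl-1,4,4-trimethylcyclohexan-1-ol | C=C(CC)[C@@H]1[C@H](C#C)[C@@](C)(O)CCC1(C)C
F2 | step 5 | triethyl{[(1S,2R,3R)-3-(but-1-en-2-yl)-2-ethynyl-1,4,4-trimethylcyclohexyl]oxy}silane | C=C(CC)[C@@H]1[C@H](C#C)[C@@](C)(O[Si](CC)(CC)CC)CCC1(C)C
F3 | step 5 | 2-[(1S,2S,6R)-6-(but-1-en-2-yl)-2,5,5-trimethyl-2-[(triethylsilyl)oxy]cyclohexyl]acetaldehyde | C=C(CC)[C@@H]1[C@H](CC=O)[C@@](C)(O[Si](CC)(CC)CC)CCC1(C)C
F4 | step 8 | 1-[(1R,2S,3S)-2-(2,2-dimethoxyethyl)-3,6,6-trimethyl-3-[(triethylsilyl)oxy]cyclohexyl]propan-1-one | CCC(=O)[C@@H]1[C@H](CC(OC)OC)[C@@](C)(O[Si](CC)(CC)CC)CCC1(C)C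
F5 | step 8 | trimethylsilyl enol ether of F4 (enol double bond toward the ethyl group) | CC=C(O[Si](C)(C)C)[C@@H]1[C@H](CC(OC)OC)[C@@](C)(O[Si](CC)(CC)CC)CCC1(C)C
F6 | step 8 | (4aS,5S,8aR)-3-methoxy-2,5,8,8-tetramethyl-5-[(triethylsilyl)oxy]octahydronaphthalen-1(2H)-one (epimers at C2 and C3) | O=C1C(C)C(OC)C[C@H]2[C@@H]1C(C)(C)CC[C@]2(C)O[Si](CC)(CC)CC
F7 | step 22 | tert-butyl{[(3S,5aS,6S,7S,9aS)-6-ethenyl-2,2,5a,7-tetramethyl-7-[(triethylsilyl)oxy]decahydro-1-benzoxepin-3-yl]oxy}dimethylsilane | C=C[C@H]1[C@]2(C)CC[C@H](O[Si](C)(C)C(C)(C)C)C(C)(C)O[C@H]2CC[C@]1(C)O[Si](CC)(CC)CC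
F8 | step 22 | 2-[(3S,5aS,6S,7S,9aS)-3-[(tert-butyldimethylsilyl)oxy]-2,2,5a,7-tetramethyl-7-[(triethylsilyl)oxy]decahydro-1-benzoxepin-6-yl]ethan-1-ol | OCC[C@H]1[C@]2(C)CC[C@H](O[Si](C)(C)C(C)(C)C)C(C)(C)O[C@H]2CC[C@]1(C)O[Si](CC)(CC)CC
F9 | step 22 | tert-butyl{[(3S,5aS,6S,7S,9aS)-6-(2-iodoethyl)-2,2,5a,7-tetramethyl-7-[(triethylsilyl)oxy]decahydro-1-benzoxepin-3-yl]oxy}dimethylsilane | ICC[C@H]1[C@]2(C)CC[C@H](O[Si](C)(C)C(C)(C)C)C(C)(C)O[C@H]2CC[C@]1(C)O[Si](CC)(CC)CC
F10 | step 22 | tertiary allylic alcohol: 33 with CH2CH2 in place of C≡C (epimers at the carbinol carbon) | OC1(CC[C@H]3[C@]4(C)CC[C@H](O[Si](C)(C)C(C)(C)C)C(C)(C)O[C@H]4CC[C@]3(C)O[Si](CC)(CC)CC)C(C)=CC[C@H]2[C@@H]1C(C)(C)CC[C@]2(C)O[Si](CC)(CC)CC
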